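The earlier runs and the new flask were computed for substances that don't exist; the scatter is artificial.

What leaves the starting material takes one partner with it, and each over-reaction product takes a second, so c(partner) can be reckoned at any moment from the readings of starting material and over-reaction product.

| flask | starting material | partner | temperature | remark | time |
|---|---|---|---|---|---|
| midnight | 0.56 M | 1.2 equiv | 0 °C | run made earlier |  |
| dusk | 0.88 M | 1.2 equiv | 33 °C | run made earlier |  |
| Sunday's | 0.40 M | 1.20 equiv | −15 °C |  | 3.0 min |
| Wednesday's | 0.40 M | 1.20 equiv | 5 °C |  | 3.0 min |
| Monday's | 0.40 M | 1.20 equiv | 45 °C |  | 3.0 min |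
| Friday's | 0.40 M | 1.20 equiv | 25 °C |  | 3.0 min |

| run | time / s | target / % | over-reaction product / % | starting material / % |
|---|---|---|---|---|
| midnight | 10.0 | 6.9 | 0 | 48.9 |
| midnight | 25.0 | 15.5 | 0.8 | 45.3 |
| midnight | 40.0 | 18.1 | 1.7 | 43.0 |
| midnight | 80.0 | 18.7 | 4.4 | 42.3 |
| dusk | 10.0 | 8.9 | 7.0 | 68.3 |
| dusk | 15.0 | 8.1 | 9.2 | 67.7 |

(standard deviation of a reading: 0.3 percentage points)

- which flask leads in share of target in all that became target or over-reaction product ("all alike" within 1.5 percentage points) (Sunday's / Wednesday's / Monday's / Friday's / all alike)
- share of target in all that became target or over-reaction product, Sunday's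
- share of target in all that became target or over-reaction product, Wednesday's
- share of target in all that became target or over-reaction product, Monday's
- share of target in all that became target or over-reaction product, Friday's

- the earlier runs were read with a standard deviation of 0.3 percentage points
- steps that have been proposed: starting material + partner <-> intermediate; intermediate <-> target + by-product; partner + target -> over-reaction product

I build the flask up step by step. With the two reversible steps, nothing becomes over-reaction product, so the asked share stands at 100%.

Now I add the drain, partner + target → over-reaction product. Between 40.0 s and 80.0 s of the midnight run, over-reaction product rises by 2.7 percentage points while target stands near 18.4% and c(partner) near 0.334 M. So I read a rate constant k of 0.0110 /M/s. The same reckoning on the dusk run, between 10.0 s and 15.0 s, reads 0.0736 /M/s, roughly, given the scatter. I let k grow by a constant factor per degree, and I take free partner as half of its charge, as at midnight.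

For Sunday's I reckon 906 s as the drain time, the inverse of k times c(partner), a pseudo-first-order lifetime of the target. Wednesday's is 286 s, Friday's 90.3 s and Monday's 28.5 s, so Sunday's is the longest. If the target pool stood steady, over-reaction product would be the run time over the drain time, counted in target. The shares would then be 83.4%, 61.4%, 33.4% and 13.7% in that order.

Last comes the pool itself. I expect it to be still climbing in cold Sunday's; a straight climb has a mean of half its end value, which gives 91.0%. In the dusk run target reads 8.9% and then 8.1%, so I expect the steady figures of the warm flasks to stand too high.

The forecast names Sunday's, with 92%, 56%, 4% and 16% for Sunday's, Wednesday's, Monday's and Friday's: “The cold flask is barely drained, because it is still approaching equilibrium.” My steady figure for Monday's is higher than the forecast's.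

Sunday's leads with 93.6%, against 56.0% for Wednesday's, 17.0% for Friday's and 4.64% for Monday's.

starting material + partner ⇌ intermediate (K = 1.80 /M, k = 0.580 /M/s, Ea = 53.0 kJ/mol, ΔH = −43.0 kJ/mol); intermediate ⇌ target + by-product (K = 0.0750 M, k = 0.0350 /s, Ea = 80.0 kJ/mol, ΔH = 2.00 kJ/mol); partner + target → over-reaction product (k = 0.0150 /M/s, Ea = 45.0 kJ/mol); (constants at 5 °C) At the end of Sunday's, target is made 6.17 times faster than it is used up. The same flask with 3.00 equiv of partner keeps 68% of that charge free, so the drain time 906 s shrinks to 264 s. The climbing-pool form then gives 74.6%, and that flask holds 76.8%.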